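The readings are simulated with constants of no real substance, noise included.

No flask gives back more than it was charged with, and no form of the catalyst on the list of suspects carries more than one substrate unit. So the catalyst can hold at most the catalyst toll, the catalyst charge as a share of the substrate charge, 15.0 %. The balance reads: product, substrate, dormant form and the share held on the catalyst sum to 100 %.

| flask | substrate | free catalyst | added ligand | remark | time |
|---|---|---|---|---|---|
| eta | 0.050 M | 7.5 mM | 14 mM | the very flask that is asked about, followed so far |  |
| beta | 0.050 M | 7.5 mM | 7 mM | run made earlier |  |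
| flask | 0.050 M | 7.5 mM | 14 mM |  | 4.0 d |

| run | time / h | product / % | substrate / % |
|---|---|---|---|
| eta | 8.00 | 41.8 | 10.0 |
| eta | 15.0 | 46.1 | 10.5 |
| eta | 25.0 | 46.9 | 8.7 |
| eta | 30.0 | 47.5 | 9.7 |
| eta | 40.0 | 46.5 | 9.4 |
| eta | 50.0 | 47.8 | 9.2 |
| eta | 60.0 | 46.8 | 9.0 |
| beta | 0.500 | 7.6 | 20.6 |
| beta | 1.00 | 15.6 | 16.1 |
| beta | 1.50 | 19.9 | 14.5 |
| beta | 2.00 | 22.5 | 14.4 |
| beta | 2.50 | 27.5 | 13.2 |
| beta | 3.00 | 30.0 | 13.0 |
| beta | 4.00 | 35.2 | 12.0 |

(scatter of a reading: 0.5 percentage points)

- ochre: at 4.0 d add free catalyst, 100 % of the amount charged, then wait 8.0 d
- green: change nothing and wait 8.0 d more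
- violet: at 4.0 d add substrate, 50.0 % of the amount charged, then wait 8.0 d
- amber: at 4.0 d take out 90 % of the product then present, then wait 8.0 d

- product taken out counts as made
- on the list of suspects stand: substrate + free catalyst <-> catalyst intermediate A; catalyst intermediate A <-> catalyst intermediate B; catalyst intermediate B <-> free catalyst + product; substrate <-> dormant form; free catalyst + added ligand <-> idle complex; catalyst intermediate B -> spent catalyst
- additions bring no volume worth counting

1. product, in percent of the substrate first charged, at 4.0 d
2. which option adds most product ("none" when 2 percentage points or less is all one gets) (ochre / green / violet / amber / none)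
3. product present, with what was taken out counted in, in percent of the substrate first charged, after green
4. product present, with what was taken out counted in, in percent of the substrate first charged, after amber

From 25.0 h on, the eta readings average 47.1 % product and 9.20 % substrate. In the beta run substrate is down to 20.6 % at 0.500 h while product stands at 7.6 %, so we freeze the pool factor, ([substrate]+[dormant form])/[substrate]. Two extreme eta flasks can be solved in the head. If the catalyst holds nothing and the plateau is an equilibrium, the factor is 5.75. If it holds the full toll and the plateau is a stall, the factor is 4.12. The beta reading at 0.500 h, with the dormant form taken as in step by then, allows a factor of at most 4.49, even with nothing held. The first extreme lies above this ceiling and the second below it. So, as far as these scattered readings tell, the eta flask holds about 11.6 % or more of the 15.0 %. The balance cannot tell spent catalyst from a live bound form, but we commit to the stall. Product then stays near 47.1 %, waiting, removing product and adding substrate give nothing, and ochre is our choice.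

The forecast gave 47 % now, 47 % after green and 68.5 % after amber, and chose violet, reading the plateau as “true equilibrium with live catalyst, not catalyst death”. There we differ.

The flask gives 47.0 % at 4.0 d, 47.0 % after green and 47.0 % after amber; ochre adds 7.8 percentage points and violet 0 points.

    substrate + free catalyst ⇌ catalyst intermediate A (K = 130 M⁻¹, k = 0.0900 M⁻¹ s⁻¹)
    catalyst intermediate A ⇌ catalyst intermediate B (K = 70.0, k = 0.00380 s⁻¹)
    catalyst intermediate B ⇌ free catalyst + product (K = 0.0310 M, k = 9.00 × 10⁻⁴ s⁻¹)
    substrate ⇌ dormant form (K = 3.30, k = 0.00140 s⁻¹)
    free catalyst + added ligand ⇌ idle complex, settled at all times (K = 26.0 M⁻¹)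
    catalyst intermediate B → spent catalyst (k = 1.50 × 10⁻⁴ s⁻¹)

At 96.0 h spent catalyst stands at 100 % of the catalyst charged. The toll, taken with the substrate and dormant form standing then, leaves 47.0 % for product. In the neighbour flask with 0.030 M of substrate the toll becomes 25.0 %, the same balance leaves 54.5 %, and that flask stands at 54.5 % product.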